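**Retrosynthetic overview**
1. C13=C14 disconnection (HWE): the whole C20 chain comes from achiral (5E,9E)-farnesylacetone 1 and triethyl phosphonoacetate 2, joined as the open-chain tetraenoate 3.
2. C4–C5 and C9–C10 disconnections: one organocatalytic, proton-initiated bicyclization of 3 closes ring A first and ring B second, and passes through the alkene isomers 4 and 5 to the Δ8(9) trans-decalin 6; this sets C5 and C10.
3. C7–O disconnection: allylic oxidation of 6 gives enone 7; substrate-controlled hydride reduction (together with the C15 ester) gives diol 8 and sets C7.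
4. Two O–acyl disconnections: diacetylation of 8 gives the target 9.

Assumption: (5E,9E)-farnesylacetone is bought as the single geometric isomer, and the (R,R) antipode of the IDPi acid is taken as the one that gives the (5R,10R) series (the (S,S) antipode is used if a test run shows the opposite sense).

Positions are given in labdane numbering. The target is the ent-labdane (5R,7R,10R)-labda-8,13E-diene-7,15-diyl diacetate, with the 7-OAc cis to the C10 methyl and H-5 trans to it. (R,R)-IDPi is a C2-symmetric imidodiphosphorimidate Brønsted acid built from two (R)-BINOL units with bulky 3,3'-aryl groups and N-pentafluorophenylsulfonyl groups.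

**Step 1**
Reactants: 1 (5E,9E)-farnesylacetone; 2 triethyl phosphonoacetate
Product: 3 ethyl (2E,6E,10E)-geranylgeranoate
Conditions: NaH, THF, 0 °C to 50 °C; chromatography to remove the minor 2Z isomer
Reagents that add atoms: none
Why: Horner–Wadsworth–Emmons olefination of the methyl ketone gives the trisubstituted enoate with the usual E preference (about 4:1), the 2Z isomer is removed on silica, and no stereocenter is formed.

**Step 2**
Reactants: 3 ethyl (2E,6E,10E)-geranylgeranoate
Product: 6 ethyl (5R,10R)-labda-8,13E-dien-15-oate, via ethyl (5R,9R,10R)-labda-7,13E-dien-15-oate 4 (not isolated), via ethyl (5R,9R,10R)-labda-8(17),13E-dien-15-oate 5 (not isolated)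
Conditions: (R,R)-IDPi (5 mol%), (CF3)3COH, −10 °C, 72 h; then 30 °C, 24 h
Reagents that add atoms: none
Why: Proposed new method: the confined chiral Brønsted acid protonates the terminal 14,15-alkene of 3 (C3 of the labdane) while the polyene is held chair–chair-folded in its pocket as a tight ion pair in the cation-stabilising fluoroalcohol, and anti addition across the two E-alkenes closes ring A (C4–C5) and then ring B (C9–C10) to the trans-decalin, setting C5 and C10 under catalyst control; because the enoate alkene is too electron-poor to attack, the C8 cation ends by proton loss to 4 and 5, which the same acid re-protonates on warming until they drain into the tetrasubstituted, hard-to-protonate Δ8(9) alkene 6 (C9 is erased, C5 and C10 are not touched); the closest known reaction type is the IDPi-catalysed hydroxyl-terminated polyene cyclization of homofarnesol-type substrates together with IDPi protonation of unactivated alkenes, here extended to a polyene with no internal nucleophile and an elimination/equilibration terminus.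

**Step 3**
Reactants: 6 ethyl (5R,10R)-labda-8,13E-dien-15-oate
Product: 7 ethyl (5R,10R)-7-oxolabda-8,13E-dien-15-oate
Conditions: CrO3 (15 equiv), 3,5-dimethylpyrazole (15 equiv), CH2Cl2, −20 °C
Reagents that add atoms: chromium trioxide, O=[Cr](=O)=O
Why: Allylic C–H oxidation with the chromium trioxide–3,5-dimethylpyrazole complex takes the ring methylene C7, whose axial C–H is aligned with the only electron-rich alkene, in preference to the C11 methylene shielded by the quaternary C10 and to the deactivated allylic positions of the enoate; C5 and C10 are not allylic and are untouched.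

**Step 4**
Reactants: 7 ethyl (5R,10R)-7-oxolabda-8,13E-dien-15-oate
Product: 8 (5R,7R,10R)-labda-8,13E-diene-7,15-diol
Conditions: i-Bu2AlH (5 equiv), CH2Cl2, −78 °C to −40 °C; aq. potassium sodium tartrate
Reagents that add atoms: none
Why: Hydride reduction converts the conjugated ester into the primary allylic alcohol and reduces the enone 1,2; axial delivery to C7 from the face opposite the C10 methyl (the sense seen for steroidal 4-en-3-ones) gives the pseudo-equatorial 7R alcohol cis to the angular methyl.

**Step 5**
Reactants: 8 (5R,7R,10R)-labda-8,13E-diene-7,15-diol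
Product: 9 (5R,7R,10R)-labda-8,13E-diene-7,15-diyl diacetate
Conditions: Ac2O, pyridine, DMAP (cat.), CH2Cl2, 0 °C to rt
Reagents that add atoms: acetic anhydride, CC(=O)OC(C)=O
Why: DMAP-catalysed acylation esterifies both the primary and the secondary allylic alcohol under basic conditions that do not ionise the allylic C–O bonds, so C7 and the 13E geometry are retained.

**Compound list**
1 | (5E,9E)-farnesylacetone, (5E,9E)-6,10,14-trimethylpentadeca-5,9,13-trien-2-one | CC(=O)CC/C=C(\C)CC/C=C(\C)CCC=C(C)C | starting material
2 | triethyl phosphonoacetate | CCOC(=O)CP(=O)(OCC)OCC | starting material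
3 | ethyl (2E,6E,10E)-3,7,11,15-tetramethylhexadeca-2,6,10,14-tetraenoate (ethyl geranylgeranoate) | CCOC(=O)/C=C(\C)CC/C=C(\C)CC/C=C(\C)CCC=C(C)C | intermediate
4 | ethyl (5R,9R,10R)-labda-7,13E-dien-15-oate (ent-labdane, trans-decalin, C9 side chain cis to the C10 methyl) | CCOC(=O)/C=C(\C)CC[C@@H]1C(C)=CC[C@@H]2C(C)(C)CCC[C@@]12C | intermediate
5 | ethyl (5R,9R,10R)-labda-8(17),13E-dien-15-oate (ent-labdane, exocyclic methylene at C8) | CCOC(=O)/C=C(\C)CC[C@@H]1C(=C)CC[C@@H]2C(C)(C)CCC[C@@]12C | intermediate
6 | ethyl (5R,10R)-labda-8,13E-dien-15-oate (ent-labdane, tetrasubstituted C8=C9) | CCOC(=O)/C=C(\C)CCC1=C(C)CC[C@@H]2C(C)(C)CCC[C@@]12C | intermediate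
7 | ethyl (5R,10R)-7-oxolabda-8,13E-dien-15-oate | CCOC(=O)/C=C(\C)CCC1=C(C)C(=O)C[C@@H]2C(C)(C)CCC[C@@]12C | intermediate
8 | (5R,7R,10R)-labda-8,13E-diene-7,15-diol (7-OH cis to the C10 methyl) | OC/C=C(\C)CCC1=C(C)[C@H](O)C[C@@H]2C(C)(C)CCC[C@@]12C | intermediate
9 | (5R,7R,10R)-labda-8,13E-diene-7,15-diyl diacetate | CC(=O)OC/C=C(\C)CCC1=C(C)[C@H](OC(C)=O)C[C@@H]2C(C)(C)CCC[C@@]12C | target

Total step count: 5. Longest linear sequence: 5 steps (1 → 3 → 6 → 7 → 8 → 9).

**Steps most likely to fail**

Step 2 (the proposed cyclization). It may give low enantioselectivity or monocyclic material, may not converge on the Δ8(9) alkene, or may let the C8 cation rearrange. Fallback with known chemistry, from 3 back to 6: the enantioselective proton-initiated polyprenoid cyclization with a stoichiometric Lewis acid-assisted chiral Brønsted acid, SnCl4 · BINOL mono(2-fluorobenzyl) ether (BINOL antipode chosen for the 5R,10R series), in toluene at −78 °C, gives the kinetic alkene isomers 4 and 5, here isolated as a mixture. TsOH·H2O in toluene at 80 °C then moves the double bond into the tetrasubstituted position and gives 6. This fallback makes no compound outside the list (F0).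

Step 3 (allylic oxidation). C11 or C17 may be oxidised as well, or the 7,11-dione may form. Fallback from 6 back to 7: SeO2 (0.5 equiv) with t-BuOOH in CH2Cl2 at rt works by an ene reaction and [2,3]-sigmatropic shift instead of direct C–H oxidation to the ketone. It places oxygen on C7 from the face opposite the C10 methyl and gives ethyl (5R,7S,10R)-7-hydroxylabda-8,13E-dien-15-oate F1. Dess–Martin periodinane in CH2Cl2 at rt oxidises it to 7; the C7 configuration of the alcohol is erased there.

Step 4 (C7 selectivity of the hydride reduction). The bulky aluminium hydride may give too much of the 7S epimer. Fallback from 7 back to 8: reagent-controlled reduction of the enone alone with (S)-2-methyl-CBS-oxazaborolidine (20 mol%) and catecholborane in toluene at −78 °C (matched with the intrinsic axial preference) gives ethyl (5R,7R,10R)-7-hydroxylabda-8,13E-dien-15-oate F2. i-Bu2AlH in CH2Cl2 at −78 °C then reduces only its ester and gives 8.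

**Further compounds**
F0 | step 2 | none | none
F1 | step 3 | ethyl (5R,7S,10R)-7-hydroxylabda-8,13E-dien-15-oate | CCOC(=O)/C=C(\C)CCC1=C(C)[C@@H](O)C[C@@H]2C(C)(C)CCC[C@@]12C
F2 | step 4 | ethyl (5R,7R,10R)-7-hydroxylabda-8,13E-dien-15-oate | CCOC(=O)/C=C(\C)CCC1=C(C)[C@H](O)C[C@@H]2C(C)(C)CCC[C@@]12C
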